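Retrosynthetic overview
1. Ring numbering: C1 (CHOH), C2=C3, C4H2, C5 (C(OH) carrying chain carbon C1'), C6H2. The route rests on the 1,3-dioxygen array O–C1–C6–C5–O of the one six-membered carbocycle. This array is an aldol retron in which C5 was a chain ketone and C6 the methyl carbon of a methyl ketone.
2. Endgame: the C1 carbinol comes from the C1 ketone of a 5-hydroxycyclohex-2-enone by hydroxyl-directed reduction followed by Mitsunobu inversion to the cis-diol. The C2=C3 bond comes from E1cB loss of a C3 silyloxy group that serves only to pass chirality to C5.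
3. Key disconnection C5–C6: an intramolecular aldol addition of an acyclic (4R)-4-silyloxy-2,6-diketone closes the only ring made in the route (the phenyl ring is bought). The C3 stereocentre sets C5 in this step.
4. The diketone comes from a three-component union. (R)-Epichlorohydrin (C2–C3–C4) is opened first by lithiated 2-methyl-1,3-dithiane (C6, C1), then by the lithiated chain dithiane (C5 and chain).
5. The chain comes from a Z-selective Wittig reaction of 12-bromododecanal with the ylide from (4-bromobutyl)benzene, followed by alkylation of 1,3-dithiane.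

Key step: step 9

Remark: the target is the cis-diol, (1S,5S) in the ring numbering above, which is (1S,3S)-1-alkylcyclohex-4-ene-1,3-diol in systematic numbering. "C16 chain" means (12Z)-16-phenylhexadec-12-en-1-yl.

Step 1
Reactants: 1 12-bromododecan-1-ol
Product: 2 12-bromododecanal
Conditions: TEMPO (2,2,6,6-tetramethylpiperidin-1-oxyl, 10 mol%), PhI(OAc)2 (1.1 equiv), CH2Cl2, rt
Reagents that add atoms: none
Why: The oxoammonium-catalysed (TEMPO) oxidation of a primary alcohol stops at the aldehyde and leaves the primary bromide alone.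

Step 2
Reactants: 3 (4-bromobutyl)benzene
Product: 4 (4-phenylbutyl)triphenylphosphonium bromide
Conditions: PPh3, MeCN, reflux
Reagents that add atoms: triphenylphosphine, c1ccc(cc1)P(c1ccccc1)c1ccccc1
Why: SN2 quaternisation of triphenylphosphine by an unhindered primary bromide is the standard entry to a Wittig salt.

Step 3
Reactants: 4 (4-phenylbutyl)triphenylphosphonium bromide; 2 12-bromododecanal
Product: 6 [(4Z)-16-bromohexadec-4-en-1-yl]benzene, via triphenyl(4-phenylbutylidene)phosphorane 5 (not isolated)
Conditions: NaN(SiMe3)2, THF, 0 °C; then 2, −78 °C to rt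
Reagents that add atoms: none
Why: In this lithium-free Wittig olefination the non-stabilised ylide 5 adds to the aldehyde much faster than it is alkylated by the primary bromide, and the kinetically formed cis-oxaphosphetane collapses to the Z-alkene.

Step 4
Reactants: 7 1,3-dithiane; 6 [(4Z)-16-bromohexadec-4-en-1-yl]benzene
Product: 9 2-[(12Z)-16-phenylhexadec-12-en-1-yl]-1,3-dithiane, via 2-lithio-1,3-dithiane 8 (not isolated)
Conditions: n-BuLi, THF, −30 °C; then 6, −78 °C to rt
Reagents that add atoms: none
Why: Corey–Seebach umpolung, in which the sulfur-stabilised carbanion displaces the primary bromide by SN2 and so installs the future C5 carbonyl carbon in masked form without touching the Z-alkene.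

Step 5
Reactants: 10 2-methyl-1,3-dithiane; 11 (R)-epichlorohydrin
Product: 14 (R)-2-methyl-2-(oxiran-2-ylmethyl)-1,3-dithiane, via 2-lithio-2-methyl-1,3-dithiane 12 (not isolated), via lithium chlorohydrin alkoxide 13 (not isolated)
Conditions: n-BuLi, THF, −20 °C; then 11 (1.2 equiv), −78 to −40 °C; then rt
Reagents that add atoms: none
Why: The dithiane anion opens the epoxide at its unsubstituted carbon rather than attacking C–Cl, and on warming alkoxide 13 closes a new epoxide by 3-exo-tet displacement of chloride, so the C–O bond at the stereocentre is never broken and the purchased configuration (future C3) carries over with the descriptor still R.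

Step 6
Reactants: 9 2-[(12Z)-16-phenylhexadec-12-en-1-yl]-1,3-dithiane; 14 (R)-2-methyl-2-(oxiran-2-ylmethyl)-1,3-dithiane
Product: 17 (2R)-1-(2-methyl-1,3-dithian-2-yl)-3-{2-[(12Z)-16-phenylhexadec-12-en-1-yl]-1,3-dithian-2-yl}propan-2-ol, via lithiated chain dithiane 15 (not isolated), via lithium alkoxide 16 (not isolated)
Conditions: n-BuLi, THF, −20 °C; then 14, DMPU, −78 to 0 °C; H2O
Reagents that add atoms: none
Why: Corey–Seebach opening of a terminal epoxide by a 2-alkyl-2-lithio-1,3-dithiane takes place by SN2 at the CH2 terminus, which forms C4–C5 and leaves the carbinol stereocentre untouched.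

Step 7
Reactants: 17 (2R)-1-(2-methyl-1,3-dithian-2-yl)-3-{2-[(12Z)-16-phenylhexadec-12-en-1-yl]-1,3-dithian-2-yl}propan-2-ol
Product: 18 tert-butyldimethylsilyl ether of 17 with (2R) configuration
Conditions: TBSOTf, 2,6-lutidine, CH2Cl2, 0 °C
Reagents that add atoms: tert-butyldimethylsilyl triflate, CC(C)(C)[Si](C)(C)OS(=O)(=O)C(F)(F)F
Why: O-silylation with the reactive silyl triflate overcomes the crowding by the two flanking dithianes and installs a non-chelating, base-tolerant group with a large equatorial preference.

Step 8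
Reactants: 18 tert-butyldimethylsilyl ether of 17
Product: 19 (4R,18Z)-4-(tert-butyldimethylsilyloxy)-22-phenyldocos-18-ene-2,6-dione
Conditions: MeI (excess), CaCO3, MeCN/H2O 9:1, 45 °C
Reagents that add atoms: water, O
Why: In this alkylative dithiane hydrolysis S-methylation makes each sulfur a leaving group and water captures the thionium ion, under neutral conditions free of oxidants and thiophilic metals, so the Z-alkene, the silyl ether and the elimination-prone β-silyloxy ketone units survive.

Step 9
Reactants: 19 (4R,18Z)-4-(tert-butyldimethylsilyloxy)-22-phenyldocos-18-ene-2,6-dione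
Product: 22 (3S,5S)-3-(tert-butyldimethylsilyloxy)-5-hydroxy-5-[(12Z)-16-phenylhexadec-12-en-1-yl]cyclohexan-1-one, via lithium C6 enolate 20 (not isolated), via lithium C5 aldolate 21 (not isolated)
Conditions: LiN(iPr)2 (LDA, 1.05 equiv, added slowly), THF (0.01 M), −78 °C; AcOH, −78 °C
Reagents that add atoms: none
Why: LDA removes a proton from the C6 methyl group and lithium enolate 20 attacks the C5 ketone through C6, forming the C5–C6 bond and lithium aldolate 21, which is protonated at −78 °C before it can revert or expel silanolate. The closest known reaction type is the intramolecular aldol addition of 1,5-diketones to 3-hydroxycyclohexanones, the ketol stage of the Robinson annulation and of the Hajos–Parrish cyclisation. The only ring formed, the carbocycle C1–C6, closes in the 6-(enolendo)-exo-trig mode. The new C5 stereocentre is controlled by the C3 stereocentre: in the chair-like transition state the C3 silyloxy group and the C16 chain are equatorial and the C5 oxygen is axial and gauche to C1, where lithium can bridge it to the enolate oxygen, so C5–OH ends up trans to C3–OTBS, which is (3S,5S), and since an axial hydroxyl with equatorial carbon substituents is also the favoured arrangement of equilibrated cyclic ketols, kinetic and thermodynamic preference should agree. The step needs deprotonation at CH3 rather than at C2, C4 or C1': a hindered amide removes methyl protons fastest under irreversible conditions, slow addition of one equivalent of base to a dilute solution suppresses double deprotonation and proton exchange, enolates at C2 or C4 could only close four-membered rings and keep their β-silyloxy group at −78 °C, and only the C1' enolate (enolexo closure onto C1) is a productive competitor. Any C5 epimer is removed by chromatography here, because after loss of the C3 oxygen it would become the enantiomer.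

Step 10
Reactants: 22 (3S,5S)-3-(tert-butyldimethylsilyloxy)-5-hydroxy-5-[(12Z)-16-phenylhexadec-12-en-1-yl]cyclohexan-1-one
Product: 23 (S)-5-hydroxy-5-[(12Z)-16-phenylhexadec-12-en-1-yl]cyclohex-2-en-1-one
Conditions: DBU (1.5 equiv), CH2Cl2, 0 °C to rt
Reagents that add atoms: none
Why: In this E1cB elimination the C1–C2 enolate expels tert-butyldimethylsilanolate, a much better leaving group than the hydroxide that would have to leave from C5, so C2=C3 forms and the relay centre is erased while C5 stays intact under short exposure to a mild amidine base.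

Step 11
Reactants: 23 (S)-5-hydroxy-5-[(12Z)-16-phenylhexadec-12-en-1-yl]cyclohex-2-en-1-one
Product: 25 (1S,3R)-1-[(12Z)-16-phenylhexadec-12-en-1-yl]cyclohex-4-ene-1,3-diol (trans-diol), via alkoxy(diacetoxy)hydridoborate 24 (not isolated)
Conditions: Me4NBH(OAc)3 (5 equiv), MeCN/AcOH 1:1, −30 °C; aq sodium potassium tartrate
Reagents that add atoms: none
Why: A boron chelate of the Narasaka–Prasad type cannot form because the ring holds the O=C1–C6–C5 torsion in the anticlinal range, so the Evans–Saksena hydroxyl-directed reduction is used instead, in which the borohydride bound to the pseudo-axial C5 oxygen (24) delivers hydride in 1,2-fashion to the same, stereoelectronically preferred axial face of C1 and sets the C1 hydroxyl trans to C5–OH (C1 is R in ring numbering).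

Step 12
Reactants: 25 (1S,3R)-1-[(12Z)-16-phenylhexadec-12-en-1-yl]cyclohex-4-ene-1,3-diol
Product: 27 (1S,5S)-5-hydroxy-5-[(12Z)-16-phenylhexadec-12-en-1-yl]cyclohex-2-en-1-yl 4-nitrobenzoate, via alkoxyphosphonium 4-nitrobenzoate 26 (not isolated)
Conditions: 4-O2NC6H4CO2H, PPh3, DIAD, THF, 0 °C
Reagents that add atoms: 4-nitrobenzoic acid, O=C(O)c1ccc(cc1)[N+](=O)[O-]
Why: In this Mitsunobu reaction only the secondary allylic hydroxyl is activated (26) and it is displaced by the acidic, nucleophilic 4-nitrobenzoate in an SN2 process with inversion, turning C1 from R to S and placing the C1 oxygen cis to the inert tertiary C5 hydroxyl.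

Step 13
Reactants: 27 (1S,5S)-5-hydroxy-5-[(12Z)-16-phenylhexadec-12-en-1-yl]cyclohex-2-en-1-yl 4-nitrobenzoate
Product: 28 (1S,3S)-1-[(12Z)-16-phenylhexadec-12-en-1-yl]cyclohex-4-ene-1,3-diol (target)
Conditions: K2CO3 (0.2 equiv), MeOH, 0 °C to rt
Reagents that add atoms: none
Why: Base-catalysed transesterification cleaves the activated ester at the acyl–oxygen bond, so the C1–O bond, both stereocentres and both alkenes are unaffected.

Compound list
1 | 12-bromododecan-1-ol | OCCCCCCCCCCCCBr | starting material
2 | 12-bromododecanal | O=CCCCCCCCCCCCBr | intermediate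
3 | (4-bromobutyl)benzene | BrCCCCc1ccccc1 | starting material
4 | (4-phenylbutyl)triphenylphosphonium bromide | [Br-].c1ccc(cc1)CCCC[P+](c1ccccc1)(c1ccccc1)c1ccccc1 | intermediate
5 | triphenyl(4-phenylbutylidene)phosphorane | c1ccc(cc1)CCCC=P(c1ccccc1)(c1ccccc1)c1ccccc1 | intermediate
6 | [(4Z)-16-bromohexadec-4-en-1-yl]benzene | BrCCCCCCCCCCC/C=C\CCCc1ccccc1 | intermediate
7 | 1,3-dithiane | C1CSCSC1 | starting material
8 | 2-lithio-1,3-dithiane | [Li]C1SCCCS1 | intermediate
9 | 2-[(12Z)-16-phenylhexadec-12-en-1-yl]-1,3-dithiane | C1(CCCCCCCCCCC/C=C\CCCc2ccccc2)SCCCS1 | intermediate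
10 | 2-methyl-1,3-dithiane | CC1SCCCS1 | starting material
11 | (R)-epichlorohydrin | ClC[C@H]1CO1 | starting material
12 | 2-lithio-2-methyl-1,3-dithiane | [Li]C1(C)SCCCS1 | intermediate
13 | lithium (R)-1-chloro-3-(2-methyl-1,3-dithian-2-yl)propan-2-olate | [Li+].CC1(C[C@@H]([O-])CCl)SCCCS1 | intermediate
14 | (R)-2-methyl-2-(oxiran-2-ylmethyl)-1,3-dithiane | CC1(C[C@@H]2CO2)SCCCS1 | intermediate
15 | 2-lithio-2-[(12Z)-16-phenylhexadec-12-en-1-yl]-1,3-dithiane | [Li]C1(CCCCCCCCCCC/C=C\CCCc2ccccc2)SCCCS1 | intermediate
16 | lithium alkoxide of 17 | [Li+].CC1(C[C@@H]([O-])CC2(CCCCCCCCCCC/C=C\CCCc3ccccc3)SCCCS2)SCCCS1 | intermediate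
17 | (2R)-1-(2-methyl-1,3-dithian-2-yl)-3-{2-[(12Z)-16-phenylhexadec-12-en-1-yl]-1,3-dithian-2-yl}propan-2-ol | CC1(C[C@@H](O)CC2(CCCCCCCCCCC/C=C\CCCc3ccccc3)SCCCS2)SCCCS1 | intermediate
18 | tert-butyldimethylsilyl ether of 17, (2R) | CC1(C[C@@H](O[Si](C)(C)C(C)(C)C)CC2(CCCCCCCCCCC/C=C\CCCc3ccccc3)SCCCS2)SCCCS1 | intermediate
19 | (4R,18Z)-4-(tert-butyldimethylsilyloxy)-22-phenyldocos-18-ene-2,6-dione | CC(=O)C[C@@H](O[Si](C)(C)C(C)(C)C)CC(=O)CCCCCCCCCCC/C=C\CCCc1ccccc1 | intermediate
20 | lithium C6 (terminal) enolate of 19 | [Li+].C=C([O-])C[C@@H](O[Si](C)(C)C(C)(C)C)CC(=O)CCCCCCCCCCC/C=C\CCCc1ccccc1 | intermediate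
21 | lithium C5 aldolate of 22 | [Li+].O=C1C[C@@H](O[Si](C)(C)C(C)(C)C)C[C@@]([O-])(CCCCCCCCCCC/C=C\CCCc2ccccc2)C1 | intermediate
22 | (3S,5S)-3-(tert-butyldimethylsilyloxy)-5-hydroxy-5-[(12Z)-16-phenylhexadec-12-en-1-yl]cyclohexan-1-one (OH trans to OTBS) | O=C1C[C@@H](O[Si](C)(C)C(C)(C)C)C[C@@](O)(CCCCCCCCCCC/C=C\CCCc2ccccc2)C1 | intermediate
23 | (S)-5-hydroxy-5-[(12Z)-16-phenylhexadec-12-en-1-yl]cyclohex-2-en-1-one | O=C1C=CC[C@@](O)(CCCCCCCCCCC/C=C\CCCc2ccccc2)C1 | intermediate
24 | tetramethylammonium diacetoxy(hydrido)borate ester of the C5 hydroxyl of 23 | O=C1C=CC[C@@](O[BH-](OC(C)=O)OC(C)=O)(CCCCCCCCCCC/C=C\CCCc2ccccc2)C1.C[N+](C)(C)C | intermediate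
25 | (1S,3R)-1-[(12Z)-16-phenylhexadec-12-en-1-yl]cyclohex-4-ene-1,3-diol (trans-diol) | O[C@H]1C=CC[C@@](O)(CCCCCCCCCCC/C=C\CCCc2ccccc2)C1 | intermediate
26 | C1 alkoxy(triphenyl)phosphonium 4-nitrobenzoate of 25 | O([C@H]1C=CC[C@@](O)(CCCCCCCCCCC/C=C\CCCc2ccccc2)C1)[P+](c1ccccc1)(c1ccccc1)c1ccccc1.[O-]C(=O)c1ccc(cc1)[N+](=O)[O-] | intermediate
27 | (1S,5S)-5-hydroxy-5-[(12Z)-16-phenylhexadec-12-en-1-yl]cyclohex-2-en-1-yl 4-nitrobenzoate (cis) | O=C(O[C@@H]1C=CC[C@@](O)(CCCCCCCCCCC/C=C\CCCc2ccccc2)C1)c3ccc(cc3)[N+](=O)[O-] | intermediate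
28 | (1S,3S)-1-[(12Z)-16-phenylhexadec-12-en-1-yl]cyclohex-4-ene-1,3-diol | O[C@@H]1C=CC[C@@](O)(CCCCCCCCCCC/C=C\CCCc2ccccc2)C1 | target

Total step count: 13.
Longest linear sequence: 11 steps (1, 3, 4, 6, 7, 8, 9, 10, 11, 12, 13).

Steps most likely to fail

Step 9. Three things may go wrong. Deprotonation may leak to C1', followed by enolexo closure onto C1. Facial selectivity at C5 may be incomplete. Proton shuffling may start premature loss of the silyloxy group.
The fallback separates enolate formation from ring closure.
- It sets out from 19. LDA with Me3SiCl present as internal quench (THF, −78 °C) should give the terminal trimethylsilyl enol ether F1.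
- N-Bromosuccinimide at −78 °C converts this into the bromomethyl ketone F2. This compound is purified, so positional isomers are removed before any C–C bond is made.
- SmI2 (2.2 equiv, THF, −78 °C) then reduces only the C–Br bond to the diiodosamarium enolate F3. This trivalent samarium enolate is formed at C6 alone under non-basic conditions.
- F3 closes onto C5 in a samarium Reformatsky-type aldol through the same chair, and aqueous work-up rejoins the route at 22.

Step 10. Expulsion of silanolate may be slow. Longer contact with base could then trigger retro-aldol opening and reclosure, which racemises C5 because no other stereocentre is left. It could also trigger a second elimination followed by aromatisation.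
The fallback exchanges the leaving group so that a weaker base is enough.
- It sets out from 22. HF·pyridine buffered with pyridine (THF, 0 °C) should give the 3,5-dihydroxy ketone F4.
- MsCl and Et3N (CH2Cl2, −20 to 0 °C) sulfonylate only the secondary hydroxyl, giving the C3 mesylate F5.
- F5 eliminates under Et3N in the same flask, and the route is rejoined at 23.

Step 12. The displacement may leak into the allylically transposed (SN2') channel or into elimination. C1 and C3 are related by the local mirror plane through C2 and C5, so transposition would erode enantiomeric or diastereomeric purity.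
The fallback avoids inversion altogether and relies on steric shielding.
- It sets out from 23. Et3SiOTf and 2,6-lutidine should give the C5 triethylsilyl ether enone F6, whose pseudo-axial silyloxy group blocks the face of C1 syn to it.
- iBu2AlH (toluene, −78 °C) reduces in 1,2-fashion from the open face to give the cis allylic alcohol silyl ether F7. This is purified from any trans isomer.
- Bu4NF buffered with AcOH (THF, 0 °C) removes the silyl group, and the route is rejoined at 28.

Further compounds
F1 | step 9 | (4R,18Z)-4-(tert-butyldimethylsilyloxy)-22-phenyl-2-(trimethylsilyloxy)docosa-1,18-dien-6-one | C=C(O[Si](C)(C)C)C[C@@H](O[Si](C)(C)C(C)(C)C)CC(=O)CCCCCCCCCCC/C=C\CCCc1ccccc1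
F2 | step 9 | (4S,18Z)-1-bromo-4-(tert-butyldimethylsilyloxy)-22-phenyldocos-18-ene-2,6-dione | BrCC(=O)C[C@@H](O[Si](C)(C)C(C)(C)C)CC(=O)CCCCCCCCCCC/C=C\CCCc1ccccc1
F3 | step 9 | diiodosamarium C6 enolate of 19 | C=C(O[Sm](I)I)C[C@@H](O[Si](C)(C)C(C)(C)C)CC(=O)CCCCCCCCCCC/C=C\CCCc1ccccc1
F4 | step 10 | (3S,5S)-3,5-dihydroxy-5-[(12Z)-16-phenylhexadec-12-en-1-yl]cyclohexan-1-one | O=C1C[C@@H](O)C[C@@](O)(CCCCCCCCCCC/C=C\CCCc2ccccc2)C1
F5 | step 10 | (1S,3S)-3-hydroxy-5-oxo-3-[(12Z)-16-phenylhexadec-12-en-1-yl]cyclohexyl methanesulfonate | O=C1C[C@@H](OS(C)(=O)=O)C[C@@](O)(CCCCCCCCCCC/C=C\CCCc2ccccc2)C1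
F6 | step 12 | (S)-5-[(12Z)-16-phenylhexadec-12-en-1-yl]-5-(triethylsilyloxy)cyclohex-2-en-1-one | O=C1C=CC[C@@](O[Si](CC)(CC)CC)(CCCCCCCCCCC/C=C\CCCc2ccccc2)C1
F7 | step 12 | (1S,5S)-5-[(12Z)-16-phenylhexadec-12-en-1-yl]-5-(triethylsilyloxy)cyclohex-2-en-1-ol | O[C@@H]1C=CC[C@@](O[Si](CC)(CC)CC)(CCCCCCCCCCC/C=C\CCCc2ccccc2)C1
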